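**Retrosynthetic overview**

- Last, three MOM ethers are removed. Before that, the C2–C1′ bond between ring C and ring B is cut by an asymmetric 1,4-addition of a chromenylboronic acid (ring B plus pyran ring D) to a purchased 5,7-dioxygenated chromone (rings A and C); this sets C2 as (S).
- Pyran ring D is cut at O1–C8a and C4–C4a (chromene numbering) back to an aryne on ring B and prenal: carbonyl [2+2], retro-4π opening to an o-quinone methide, oxa-6π closure (O1–C2).
- Enabling feature: C8a and C4a are ortho carbons of ring B carrying O1 and the cis-vinyl carbon C4 of a 2,2-dimethyl-2H-pyran, which is the electrocyclised form of a vinyl o-quinone methide. The hydroxyl on the neighbouring C8 is carried as a pinacolboronate, a σ-donor that steers the carbonyl oxygen to C8a and is oxidised to OH afterwards; Cl at C6 is the handle for the later boronic acid.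
- Order of ring formation: ring B is present from the start (phenol 1); a transient benzoxete and then ring D form in step 4; rings A and C come preformed and are joined to ring B in step 9.

Key step: step 4

Remark: the stereocentre of the target SMILES is (2S) (O1 > aryl > C3 > H); the sense of induction of the ligand in step 9 is assigned by analogy with cyclic enones, and the antipodal ligand is used if the first run shows the opposite sense.
Remark: compounds 1, 6 and 15 are taken as purchasable (1 is otherwise available by dibromination of 4-chlorophenol).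

Step 1
Reactants: 1 2,6-dibromo-4-chlorophenol
Product: 3 2-bromo-4-chloro-6-(trimethylsilyl)phenol, via aryl trimethylsilyl ether 2 (not isolated)
Conditions: HMDS, THF, reflux, then evaporate; n-BuLi (1.05 equiv), THF, −78 °C → rt; aq. NH4Cl
Reagents that add atoms: hexamethyldisilazane, C[Si](C)(C)N[Si](C)(C)C
Why: O-silylation, bromine–lithium exchange and anionic 1,3 O→C silyl shift (retro-Brook rearrangement) is the standard entry to o-silylphenols; one equivalent of n-BuLi exchanges one C–Br bond only, C–Cl is inert at −78 °C and the aryllithium has no ortho halogen to eliminate.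

Step 2
Reactants: 3 2-bromo-4-chloro-6-(trimethylsilyl)phenol
Product: 4 4-chloro-2-(4,4,5,5-tetramethyl-1,3,2-dioxaborolan-2-yl)-6-(trimethylsilyl)phenol
Conditions: n-BuLi (2.2 equiv), Et2O, −78 → 0 °C; i-PrOBpin, −78 °C → rt; aq. NH4Cl
Reagents that add atoms: 2-isopropoxy-4,4,5,5-tetramethyl-1,3,2-dioxaborolane, CC(C)OB1OC(C)(C)C(C)(C)O1
Why: O-deprotonation and bromine–lithium exchange give the O,C-dilithio species, which is trapped at carbon by the borate ester (lithiation–borylation), while C–Cl and C–Si are untouched.

Step 3
Reactants: 4 4-chloro-2-(4,4,5,5-tetramethyl-1,3,2-dioxaborolan-2-yl)-6-(trimethylsilyl)phenol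
Product: 5 4-chloro-2-(4,4,5,5-tetramethyl-1,3,2-dioxaborolan-2-yl)-6-(trimethylsilyl)phenyl trifluoromethanesulfonate
Conditions: Tf2O, pyridine, CH2Cl2, 0 °C → rt
Reagents that add atoms: trifluoromethanesulfonic anhydride, O=S(=O)(OS(=O)(=O)C(F)(F)F)C(F)(F)F
Why: O-sulfonylation of the phenol gives the o-silylaryl triflate needed for mild fluoride-induced aryne generation; pinacolboronate and aryl silane are inert to Tf2O/pyridine.

Step 4
Reactants: 5 4-chloro-2-(4,4,5,5-tetramethyl-1,3,2-dioxaborolan-2-yl)-6-(trimethylsilyl)phenyl trifluoromethanesulfonate; 6 prenal (3-methylbut-2-enal, 4 equiv)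
Product: 10 2-(6-chloro-2,2-dimethyl-2H-chromen-8-yl)-4,4,5,5-tetramethyl-1,3,2-dioxaborolane, via aryne 7 (not isolated), via benzoxete 8 (not isolated), via o-quinone methide 9 (not isolated)
Conditions: CsF (3 equiv), MeCN, 0 °C → rt, slow addition of 5 to CsF and 6
Reagents that add atoms: none
Why: Proposed new method: fluoride attacks silicon of 5 and triflate leaves to give aryne 7; the carbonyl oxygen of prenal adds to the aryne carbon flanked by boron and the aryl anion so formed closes on the oxocarbenium carbon (stepwise polar [2+2]) to benzoxete 8, which opens by retro-4π electrocyclisation to o-quinone methide 9 and recloses by thermal disrotatory oxa-6π electrocyclisation, rearomatisation of ring B being the driving force. The closest known reaction types are the fluoride-induced annulation of arynes from o-silylaryl triflates with α,β-unsaturated aldehydes to 2H-chromenes and the ortho-selective addition of heteroatom nucleophiles to 3-borylbenzynes and 3-silylbenzynes; new is the use of the boryl group to steer a carbonyl [2+2]. Ring closures: the transient oxete ring by C–C bond formation of the aryl anion onto the oxocarbenium ion (4-exo), the pyran ring by 6π electrocyclisation forming O1–C2. No stereocentre is created (8 is racemic and transient, C2 of 10 carries two methyl groups), and the E and Z forms of 9 can interconvert by reclosure to 8 or by rotation in the phenoxide/allyl cation resonance form, only the Z form cyclising. The step needs regioselectivity, secured by the electropositive boron, which polarises the aryne so that the carbon next to it is the electrophilic one and the aryl anion develops away from it (the chlorine para to this carbon acts in the same sense and the in-plane carbonyl lone pair is a small nucleophile). It also needs fluoride to attack silicon and not boron, and the o-quinone methide to close intramolecularly before a second aryne captures it, which the easy loss of Me3SiF next to triflate, the excess of prenal and the slow generation of 7 should secure.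

Step 5
Reactants: 10 2-(6-chloro-2,2-dimethyl-2H-chromen-8-yl)-4,4,5,5-tetramethyl-1,3,2-dioxaborolane
Product: 11 6-chloro-2,2-dimethyl-2H-chromen-8-ol
Conditions: 30% aq. H2O2, 1 M NaOH, THF, 0 °C; aq. Na2S2O3
Reagents that add atoms: hydrogen peroxide, OO
Why: ipso-oxidation of the arylboronate (1,2-aryl shift from boron to oxygen in the hydroperoxide ate complex) unmasks the C8 hydroxyl; nucleophilic alkaline peroxide should not epoxidise the electron-rich chromene alkene.

Step 6
Reactants: 11 6-chloro-2,2-dimethyl-2H-chromen-8-ol
Product: 12 6-chloro-8-(methoxymethoxy)-2,2-dimethyl-2H-chromene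
Conditions: MOMCl, i-Pr2NEt, CH2Cl2, 0 °C → rt
Reagents that add atoms: chloromethyl methyl ether, COCCl
Why: O-alkylation of the phenol (acetal ether formation) masks the acidic OH for the palladium and rhodium steps with the same group as on the chromone, so that one final operation removes all three.

Step 7
Reactants: 12 6-chloro-8-(methoxymethoxy)-2,2-dimethyl-2H-chromene
Product: 14 [8-(methoxymethoxy)-2,2-dimethyl-2H-chromen-6-yl]boronic acid, via pinacol boronate 13 (not isolated)
Conditions: Pd2(dba)3 (1 mol %), XPhos, B2pin2, KOAc, 1,4-dioxane, 100 °C; filter; NaIO4, NH4OAc, acetone/H2O, rt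
Reagents that add atoms: bis(pinacolato)diboron, CC1(C)OB(OC1(C)C)B1OC(C)(C)C(C)(C)O1; water, O
Why: Miyaura borylation of the electron-rich aryl chloride with a bulky biarylphosphine ligand, then oxidative cleavage of the pinacol ester by periodate, gives the free boronic acid needed for the base-free rhodium step; alkene and MOM ether are inert to both stages.

Step 8
Reactants: 15 5,7-dihydroxy-4H-chromen-4-one
Product: 16 5,7-bis(methoxymethoxy)-4H-chromen-4-one
Conditions: NaH (2.5 equiv), MOMCl (2.5 equiv), DMF, 0 °C → rt
Reagents that add atoms: chloromethyl methyl ether, COCCl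
Why: Williamson-type O-alkylation of both phenoxides; the strong base is chosen because the 5-OH is hydrogen-bonded to the C4 carbonyl and sluggish with amine bases.

Step 9
Reactants: 14 [8-(methoxymethoxy)-2,2-dimethyl-2H-chromen-6-yl]boronic acid (1.5 equiv); 16 5,7-bis(methoxymethoxy)-4H-chromen-4-one
Product: 17 (2S)-5,7-bis(methoxymethoxy)-2-[8-(methoxymethoxy)-2,2-dimethyl-2H-chromen-6-yl]-2,3-dihydro-4H-chromen-4-one
Conditions: [Rh(OH)(cod)]2 (2.5 mol %), (S)-MeO-F12-BIPHEP (5.5 mol %), toluene/H2O (10:1), 30 °C
Reagents that add atoms: none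
Why: Hayashi–Miyaura asymmetric 1,4-addition (boron-to-rhodium transmetalation, enantioface-selective insertion of the chromone C2=C3 bond into the aryl–Rh bond, protonolysis of the rhodium enolate by water) sets C2 under catalyst control by the C2-symmetric bisphosphine, the (S)-ligand being assumed to give (2S); the base-free, low-temperature conditions allowed by the electron-poor ligand should avoid chromone ring opening and retro-oxa-Michael racemisation of the product.

Step 10
Reactants: 17 (2S)-5,7-bis(methoxymethoxy)-2-[8-(methoxymethoxy)-2,2-dimethyl-2H-chromen-6-yl]-2,3-dihydro-4H-chromen-4-one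
Product: 18 (2S)-5,7-dihydroxy-2-(8-hydroxy-2,2-dimethyl-2H-chromen-6-yl)-2,3-dihydro-4H-chromen-4-one (target)
Conditions: 3 M aq. HCl, MeOH, 50 °C
Reagents that add atoms: none
Why: acid-catalysed acetal methanolysis removes the three aryl MOM ethers; dilute acid should leave the 2,2-dimethyl-2H-chromene intact, and C2 is not epimerised because flavanone racemisation runs through base-induced ring opening to the 2′-hydroxychalcone.

**Compound list**

1 | 2,6-dibromo-4-chlorophenol | Oc1c(Br)cc(Cl)cc1Br | starting material
2 | (2,6-dibromo-4-chlorophenoxy)trimethylsilane | C[Si](C)(C)Oc1c(Br)cc(Cl)cc1Br | intermediate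
3 | 2-bromo-4-chloro-6-(trimethylsilyl)phenol | C[Si](C)(C)c1cc(Cl)cc(Br)c1O | intermediate
4 | 4-chloro-2-(4,4,5,5-tetramethyl-1,3,2-dioxaborolan-2-yl)-6-(trimethylsilyl)phenol | CC1(C)OB(OC1(C)C)c1cc(Cl)cc([Si](C)(C)C)c1O | intermediate
5 | 4-chloro-2-(4,4,5,5-tetramethyl-1,3,2-dioxaborolan-2-yl)-6-(trimethylsilyl)phenyl trifluoromethanesulfonate | CC1(C)OB(OC1(C)C)c1cc(Cl)cc([Si](C)(C)C)c1OS(=O)(=O)C(F)(F)F | intermediate
6 | prenal (3-methylbut-2-enal) | CC(C)=CC=O | starting material
7 | 5-chloro-3-(4,4,5,5-tetramethyl-1,3,2-dioxaborolan-2-yl)benzyne (1,2-didehydrobenzene) | CC1(C)OB(OC1(C)C)C1=CC(Cl)=CC#C1 | intermediate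
8 | 4-chloro-2-(2-methylprop-1-en-1-yl)-6-(4,4,5,5-tetramethyl-1,3,2-dioxaborolan-2-yl)-2H-benzo[b]oxete (racemic) | CC(C)=CC1Oc2c(B3OC(C)(C)C(C)(C)O3)cc(Cl)cc12 | intermediate
9 | (6Z)-4-chloro-6-(3-methylbut-2-en-1-ylidene)-2-(4,4,5,5-tetramethyl-1,3,2-dioxaborolan-2-yl)cyclohexa-2,4-dien-1-one | CC(C)=C/C=C1/C=C(Cl)C=C(B2OC(C)(C)C(C)(C)O2)C1=O | intermediate
10 | 2-(6-chloro-2,2-dimethyl-2H-chromen-8-yl)-4,4,5,5-tetramethyl-1,3,2-dioxaborolane | CC1(C)C=Cc2cc(Cl)cc(B3OC(C)(C)C(C)(C)O3)c2O1 | intermediate
11 | 6-chloro-2,2-dimethyl-2H-chromen-8-ol | CC1(C)C=Cc2cc(Cl)cc(O)c2O1 | intermediate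
12 | 6-chloro-8-(methoxymethoxy)-2,2-dimethyl-2H-chromene | COCOc1cc(Cl)cc2C=CC(C)(C)Oc12 | intermediate
13 | 2-[8-(methoxymethoxy)-2,2-dimethyl-2H-chromen-6-yl]-4,4,5,5-tetramethyl-1,3,2-dioxaborolane | COCOc1cc(B2OC(C)(C)C(C)(C)O2)cc2C=CC(C)(C)Oc12 | intermediate
14 | [8-(methoxymethoxy)-2,2-dimethyl-2H-chromen-6-yl]boronic acid | COCOc1cc(B(O)O)cc2C=CC(C)(C)Oc12 | intermediate
15 | 5,7-dihydroxy-4H-chromen-4-one | O=c1ccoc2cc(O)cc(O)c12 | starting material
16 | 5,7-bis(methoxymethoxy)-4H-chromen-4-one | COCOc1cc(OCOC)c2c(c1)occc2=O | intermediate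
17 | (2S)-5,7-bis(methoxymethoxy)-2-[8-(methoxymethoxy)-2,2-dimethyl-2H-chromen-6-yl]-2,3-dihydro-4H-chromen-4-one | CC1(C)C=Cc2cc([C@@H]3CC(=O)c4c(OCOC)cc(OCOC)cc4O3)cc(OCOC)c2O1 | intermediate
18 | (2S)-5,7-dihydroxy-2-(8-hydroxy-2,2-dimethyl-2H-chromen-6-yl)-2,3-dihydro-4H-chromen-4-one | CC1(C)C=Cc2cc([C@@H]3CC(=O)c4c(O)cc(O)cc4O3)cc(O)c2O1 | target

Total step count: 10. Longest linear sequence: 9 steps (steps 1–7, 9 and 10); step 8 is the one-step side branch.

**Steps most likely to fail**

1. Step 4 (Proposed new method). What may go wrong: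
- attack of the carbonyl oxygen at the aryne carbon remote from boron (wrong regiochemistry);
- binding of fluoride to boron followed by C–B instead of C–Si cleavage, so that the aryne forms on the other side of the triflate and the boron handle is lost;
- capture of the o-quinone methide by a second aryne;
- fluoride-induced self-condensation of prenal.

Fallback (known chemistry): it sets out from prenal 6 and comes back to the route at boronate 13; steps 1–6 are then not needed. Purchased catechol is mono-protected (NaH, 1 equiv, MOMCl, DMF) to 2-(methoxymethoxy)phenol F1. Its aryloxide ArOTi(OEt)3 (Ti(OEt)4, toluene, ethanol distilled off) is condensed with 6 at reflux to give 8-(methoxymethoxy)-2,2-dimethyl-2H-chromene F2; this is the classical phenol/enal chromene synthesis (ortho C-alkylation, dehydration to the o-quinone methide, oxa-6π closure). Iridium-catalysed C–H borylation ([Ir(OMe)(cod)]2, 4,4′-di-tert-butyl-2,2′-bipyridine, B2pin2, THF, 80 °C) then borylates C6, the only aryl C–H without an ortho substituent, to give 13, which enters the periodate stage of step 7.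

2. Step 9. What may go wrong: slow carborhodation of the electron-rich vinylogous ester, competing protodeboronation of the arylboronic acid, or insufficient or reversed facial selectivity.

Fallback: it sets out from 14 and 16 and comes back at 17. The same C–C bond is made without asymmetric induction under cationic divalent palladium catalysis (Pd(OCOCF3)2, 2,2′-bipyridine, NH4PF6, H2O, 1,2-dichloroethane, 60 °C) to give the racemic 5,7-bis(methoxymethoxy)-2-[8-(methoxymethoxy)-2,2-dimethyl-2H-chromen-6-yl]-2,3-dihydro-4H-chromen-4-one F3. Preparative chromatography on a polysaccharide chiral stationary phase separates 17 from the (2R)-5,7-bis(methoxymethoxy)-2-[8-(methoxymethoxy)-2,2-dimethyl-2H-chromen-6-yl]-2,3-dihydro-4H-chromen-4-one F4. F4 is re-racemised with catalytic DBU (reversible retro-oxa-Michael opening to the 2′-hydroxychalcone) and recycled.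

3. Step 2. What may go wrong: incomplete halogen–metal exchange on the electron-rich ArOLi, and protonation or butylation of the aryllithium before borylation.

Fallback: it sets out from 3 and comes back at 5, with the order of events reversed and the C–B bond made by palladium catalysis instead of an organolithium. Phenol 3 is triflated (Tf2O, pyridine, CH2Cl2) to 2-bromo-4-chloro-6-(trimethylsilyl)phenyl trifluoromethanesulfonate F5. Miyaura borylation (PdCl2(dppf), B2pin2, KOAc, 1,4-dioxane, 80 °C) then converts the C–Br bond into the boronate 5; oxidative addition at C–Br should be faster than at the doubly ortho-substituted C–OTf and at C–Cl.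

**Further compounds**

F1 | step 4 | 2-(methoxymethoxy)phenol | COCOc1ccccc1O
F2 | step 4 | 8-(methoxymethoxy)-2,2-dimethyl-2H-chromene | COCOc1cccc2C=CC(C)(C)Oc12
F3 | step 9 | racemic 5,7-bis(methoxymethoxy)-2-[8-(methoxymethoxy)-2,2-dimethyl-2H-chromen-6-yl]-2,3-dihydro-4H-chromen-4-one | CC1(C)C=Cc2cc(C3CC(=O)c4c(OCOC)cc(OCOC)cc4O3)cc(OCOC)c2O1
F4 | step 9 | (2R)-5,7-bis(methoxymethoxy)-2-[8-(methoxymethoxy)-2,2-dimethyl-2H-chromen-6-yl]-2,3-dihydro-4H-chromen-4-one | CC1(C)C=Cc2cc([C@H]3CC(=O)c4c(OCOC)cc(OCOC)cc4O3)cc(OCOC)c2O1
F5 | step 2 | 2-bromo-4-chloro-6-(trimethylsilyl)phenyl trifluoromethanesulfonate | C[Si](C)(C)c1cc(Cl)cc(Br)c1OS(=O)(=O)C(F)(F)F
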